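**Retrosynthetic overview**
- The C8–OOH bond, the C8 centre and the E-6,7 alkene come last, from a photochemical singlet-oxygen ene reaction on the 7,8-alkene of the epoxy lactone.
- The 11,12-epoxide (third ring) is put on the macrocyclic diene lactone while the 7,8-alkene is masked as a bromoether through the C4 hydroxyl.
- The δ-lactone (second ring) comes from the isopropenyl group and the C3 hydroxyl by hydroboration and oxidative lactonization, with C15 set by equilibration.
- The 14-membered carbocycle (first ring) is closed at C3–C4 by an electrochemical pinacol coupling of an acyclic keto aldehyde; C3 is then reset by oxidation and chelation-controlled reduction.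
- The keto aldehyde comes from (R)-limonene (the only bought stereocentre, C1) by ring ozonolysis and two rounds of methyl ketone → alkyne → methylalumination → conjugate addition to methyl vinyl ketone.

Assumption: macrocycles are named with cembrane numbering (ring C1–C14; C15 on C1 carries C16 and C17; methyls C18, C19, C20 sit on C4, C8, C12), and the one compound formed as a C15 epimer pair has that centre left open in its SMILES.

Step 1
Reactants: 1 (R)-(+)-limonene
Product: 2 (5R)-7,7-dimethoxy-5-(prop-1-en-2-yl)heptan-2-one
Conditions: O3 (1.0 equiv), CH2Cl2/MeOH 5:1, −78 °C; TsOH·H2O (cat.), −78 °C to rt; Me2S, rt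
Reagents that add atoms: ozone, [O-][O+]=O; methanol, CO
Why: The trisubstituted ring alkene is ozonized faster than the isopropenyl group and, in methanol, the carbonyl oxide forms on the methyl-bearing carbon, so acid acetalizes the free aldehyde and reduction gives the methyl ketone (ozonolysis with unsymmetrical work-up), the limonene stereocentre (later C1) being untouched.

Step 2
Reactants: 2 (5R)-7,7-dimethoxy-5-(prop-1-en-2-yl)heptan-2-one
Product: 4 (3R)-1,1-dimethoxy-3-(prop-1-en-2-yl)hept-6-yne, via enol phosphate 3 (not isolated)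
Conditions: LiN(iPr)2 (1.1 equiv), THF, −78 °C; ClP(O)(OEt)2, −78 °C to rt; LiN(iPr)2 (2.3 equiv), −78 °C to rt; H2O
Reagents that add atoms: none
Why: Kinetic deprotonation on the methyl side gives the terminal enol phosphate, which loses diethyl phosphate with excess amide base to give the terminal alkyne (Negishi methyl ketone to alkyne conversion), while the acetal and the stereocentre are inert to base.

Step 3
Reactants: 4 (3R)-1,1-dimethoxy-3-(prop-1-en-2-yl)hept-6-yne; 5 but-3-en-2-one
Product: 7 (5E,9R)-11,11-dimethoxy-6-methyl-9-(prop-1-en-2-yl)undec-5-en-2-one, via alkenylalane 6 (not isolated)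
Conditions: AlMe3 (2.5 equiv), Cp2ZrCl2 (0.2 equiv), H2O (1 equiv), CH2Cl2, −25 °C to 0 °C; volatiles removed; 5 (2 equiv), Ni(acac)2 (0.1 equiv), THF, −25 °C to 0 °C; aq. work-up
Reagents that add atoms: trimethylaluminium, C[Al](C)C
Why: Zirconium-catalysed methylalumination is a syn addition that puts the methyl on the internal alkyne carbon and gives only the E-alkenylalane, whose alkenyl group is then transferred 1,4 to the enone under nickel catalysis (Negishi carboalumination followed by conjugate addition), so the E-11,12 alkene geometry is fixed by mechanism.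

Step 4
Reactants: 7 (5E,9R)-11,11-dimethoxy-6-methyl-9-(prop-1-en-2-yl)undec-5-en-2-one
Product: 9 (5E,9R)-11,11-dimethoxy-6-methyl-9-(prop-1-en-2-yl)undec-5-en-1-yne, via enol phosphate 8 (not isolated)
Conditions: LiN(iPr)2 (1.1 equiv), THF, −78 °C; ClP(O)(OEt)2, −78 °C to rt; LiN(iPr)2 (2.3 equiv), −78 °C to rt; H2O
Reagents that add atoms: none
Why: The same kinetic enol phosphate formation and elimination as in step 2 (Negishi methyl ketone to alkyne conversion) turns the new methyl ketone into the next terminal alkyne without touching the trisubstituted alkene.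

Step 5
Reactants: 9 (5E,9R)-11,11-dimethoxy-6-methyl-9-(prop-1-en-2-yl)undec-5-en-1-yne; 5 but-3-en-2-one
Product: 12 (3R,6E,10E)-6,10-dimethyl-14-oxo-3-(prop-1-en-2-yl)pentadeca-6,10-dienal, via alkenylalane 10 (not isolated), via keto acetal 11 (not isolated)
Conditions: AlMe3 (2.5 equiv), Cp2ZrCl2 (0.2 equiv), H2O (1 equiv), CH2Cl2, −25 °C to 0 °C; volatiles removed; 5 (2 equiv), Ni(acac)2 (0.1 equiv), THF, −25 °C to 0 °C; aq. work-up; then 1 M HCl, THF, rt
Reagents that add atoms: trimethylaluminium, C[Al](C)C; water, O
Why: A second syn methylalumination and nickel-catalysed conjugate addition (Negishi carboalumination followed by conjugate addition) installs the E-7,8 alkene and the C4 methyl ketone, and dilute acid then hydrolyses the dimethyl acetal to the C3 aldehyde.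

Step 6
Reactants: 12 (3R,6E,10E)-6,10-dimethyl-14-oxo-3-(prop-1-en-2-yl)pentadeca-6,10-dienal
Product: 14 (1R,3S,4S,7E,11E)-cembra-7,11,15-triene-3,4-diol, via bis-silyl ether 13 (not isolated)
Conditions: SmI2 (0.15 equiv), Me3SiCl (4 equiv), n-Bu4NPF6 (0.1 M), THF, divided cell, carbon-felt cathode, Mg anode, 2 mA cm−2, 12 added over 12 h (final 2 mM), 20 °C; then K2CO3 (cat.), MeOH, rt
Reagents that add atoms: none
Why: Proposed new method: divalent samarium, regenerated at the cathode while Me3SiCl strips the trivalent metal from the product, reduces the aldehyde to a metal-bound ketyl that is kept below millimolar concentration and adds across the chain to the samarium-coordinated methyl ketone, so that the C3–C4 bond and the fourteen-membered ring form in one cathodic step (closest known reaction type: SmI2 or low-valent titanium pinacol macrocyclization of keto aldehydes and samarium-electrocatalysed intermolecular pinacol coupling, not yet shown as an electrocatalytic macrocyclization of an aliphatic keto aldehyde), and in the closing geometry both oxygens sit on one samarium, the ring bonds to C2 and C5 are anti and the bulky metal-bound oxygen at C3 lies away from the C1 isopropenyl group, which makes C4 S under control of C1 (C3 forms as S and is reset in step 8).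

Step 7
Reactants: 14 (1R,3S,4S,7E,11E)-cembra-7,11,15-triene-3,4-diol
Product: 15 (1R,4S,7E,11E)-4-hydroxycembra-7,11,15-trien-3-one
Conditions: Dess–Martin periodinane (1.2 equiv), CH2Cl2, 0 °C to rt
Reagents that add atoms: none
Why: Dess–Martin oxidation takes only the secondary C3 carbinol to the ketone because the tertiary C4 alcohol cannot be oxidized, which erases the unwanted C3 configuration and leaves an α-hydroxy ketone.

Step 8
Reactants: 15 (1R,4S,7E,11E)-4-hydroxycembra-7,11,15-trien-3-one
Product: 16 (1R,3R,4S,7E,11E)-cembra-7,11,15-triene-3,4-diol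
Conditions: Zn(BH4)2 (1.5 equiv), Et2O, −30 °C
Reagents that add atoms: none
Why: Zinc chelates the C4 hydroxyl and the C3 carbonyl oxygen and hydride arrives on the open outer face, syn to the small C4 methyl and away from ring carbon C5 (chelation-controlled reduction of an α-hydroxy ketone), which gives the anti diol and so sets C3 as R from 4S.

Step 9
Reactants: 16 (1R,3R,4S,7E,11E)-cembra-7,11,15-triene-3,4-diol
Product: 17 (1R,3R,4S,7E,11E,15RS)-cembra-7,11-diene-3,4,16-triol
Conditions: 9-BBN (4 equiv), THF, 0 °C to rt; then NaOH, H2O2, 0 °C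
Reagents that add atoms: hydrogen peroxide, OO
Why: 9-BBN adds to the unhindered 1,1-disubstituted isopropenyl group far faster than to the trisubstituted ring alkenes and places boron on the terminal carbon (anti-Markovnikov hydroboration–oxidation), C15 forming as an epimer pair that converges in step 10.

Step 10
Reactants: 17 (1R,3R,4S,7E,11E,15RS)-cembra-7,11-diene-3,4,16-triol
Product: 18 (1R,3R,4S,7E,11E,15S)-4-hydroxycembra-7,11-dien-16,3-olide
Conditions: [Cu(MeCN)4]OTf (10 mol %), 2,2′-bipyridine, TEMPO, N-methylimidazole, air, MeCN, rt; then DBU (1 equiv), 50 °C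
Reagents that add atoms: none
Why: The copper/nitroxyl aerobic system oxidizes only the primary alcohol, whose six-membered lactol with the C3 hydroxyl is oxidized on to the δ-lactone (oxidative lactonization), and DBU then equilibrates the enolizable C15 centre to the all-equatorial lactone with the methyl trans to C14, which is 15S.

Step 11
Reactants: 18 (1R,3R,4S,7E,11E,15S)-4-hydroxycembra-7,11-dien-16,3-olide
Product: 20 (1R,3R,4S,7S,8R,11S,12S,15S)-8-bromo-4,7:11,12-diepoxycembran-16,3-olide, via bromoether 19 (not isolated)
Conditions: NBS (1.05 equiv), CH2Cl2, −40 °C; then mCPBA (1.2 equiv), 0 °C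
Reagents that add atoms: N-bromosuccinimide, O=C1CCC(=O)N1Br; 3-chloroperoxybenzoic acid, OOC(=O)c1cccc(Cl)c1
Why: NBS engages only the 7,8-alkene because the C4 hydroxyl traps its bromonium ion by anti 5-exo bromoetherification (a 6-endo regioisomer or the other anti adduct would be unmasked equally in step 12), after which the peracid can only epoxidize the E-11,12 alkene and is expected to do so from the outer face of the ring (Prilezhaev epoxidation under macrocyclic control by the ring stereocentres), giving 11S,12S.

Step 12
Reactants: 20 (1R,3R,4S,7S,8R,11S,12S,15S)-8-bromo-4,7:11,12-diepoxycembran-16,3-olide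
Product: 21 (1R,3R,4S,7E,11S,12S,15S)-11,12-epoxy-4-hydroxycembr-7-en-16,3-olide
Conditions: Zn dust (10 equiv), EtOH/H2O 9:1, 45 °C
Reagents that add atoms: none
Why: Zinc inserts into the tertiary C–Br bond and expels the β-alkoxide (Boord-type reductive elimination), which returns the C4 alcohol and the 7,8-alkene in the E geometry that the ring was built around, while the epoxide and the lactone are inert to zinc.

Step 13
Reactants: 21 (1R,3R,4S,7E,11S,12S,15S)-11,12-epoxy-4-hydroxycembr-7-en-16,3-olide
Product: 22 (1R,3R,4S,6E,8S,11S,12S,15S)-11,12-epoxy-8-hydroperoxy-4-hydroxycembr-6-en-16,3-olide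
Conditions: O2, tetraphenylporphyrin (1 mol %), white LEDs, CH2Cl2, −20 °C
Reagents that add atoms: dioxygen, O=O
Why: Singlet oxygen from the excited porphyrin undergoes the Schenck ene reaction at the only remaining alkene, taking an allylic hydrogen from the crowded side (C6 in competition with C19, cis effect) and bonding to C8 suprafacially on the exposed outer face, which gives the tertiary 8S hydroperoxide and the new E-6,7 alkene under control of the ring stereocentres, the 7-hydroperoxy-8(19)-ene isomer being the expected by-product.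

**Compound list**
1 | (R)-(+)-limonene, (4R)-1-methyl-4-(prop-1-en-2-yl)cyclohex-1-ene | CC1=CC[C@@H](CC1)C(C)=C | starting material
2 | (5R)-7,7-dimethoxy-5-(prop-1-en-2-yl)heptan-2-one | CC(=O)CC[C@H](CC(OC)OC)C(C)=C | intermediate
3 | diethyl (5R)-7,7-dimethoxy-5-(prop-1-en-2-yl)hept-1-en-2-yl phosphate | C=C(OP(=O)(OCC)OCC)CC[C@H](CC(OC)OC)C(C)=C | intermediate
4 | (3R)-1,1-dimethoxy-3-(prop-1-en-2-yl)hept-6-yne | C#CCC[C@H](CC(OC)OC)C(C)=C | intermediate
5 | but-3-en-2-one (methyl vinyl ketone) | C=CC(C)=O | starting material
6 | [(1E,5R)-7,7-dimethoxy-2-methyl-5-(prop-1-en-2-yl)hept-1-en-1-yl]dimethylalane | C[Al](C)/C=C(\C)CC[C@H](CC(OC)OC)C(C)=C | intermediate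
7 | (5E,9R)-11,11-dimethoxy-6-methyl-9-(prop-1-en-2-yl)undec-5-en-2-one | CC(=O)CC/C=C(\C)CC[C@H](CC(OC)OC)C(C)=C | intermediate
8 | diethyl (5E,9R)-11,11-dimethoxy-6-methyl-9-(prop-1-en-2-yl)undeca-1,5-dien-2-yl phosphate | C=C(OP(=O)(OCC)OCC)CC/C=C(\C)CC[C@H](CC(OC)OC)C(C)=C | intermediate
9 | (5E,9R)-11,11-dimethoxy-6-methyl-9-(prop-1-en-2-yl)undec-5-en-1-yne | C#CCC/C=C(\C)CC[C@H](CC(OC)OC)C(C)=C | intermediate
10 | [(1E,5E,9R)-11,11-dimethoxy-2,6-dimethyl-9-(prop-1-en-2-yl)undeca-1,5-dien-1-yl]dimethylalane | C[Al](C)/C=C(\C)CC/C=C(\C)CC[C@H](CC(OC)OC)C(C)=C | intermediate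
11 | (5E,9E,13R)-15,15-dimethoxy-6,10-dimethyl-13-(prop-1-en-2-yl)pentadeca-5,9-dien-2-one | CC(=O)CC/C=C(\C)CC/C=C(\C)CC[C@H](CC(OC)OC)C(C)=C | intermediate
12 | (3R,6E,10E)-6,10-dimethyl-14-oxo-3-(prop-1-en-2-yl)pentadeca-6,10-dienal | CC(=O)CC/C=C(\C)CC/C=C(\C)CC[C@H](CC=O)C(C)=C | intermediate
13 | (1R,3S,4S,7E,11E)-3,4-bis(trimethylsilyloxy)cembra-7,11,15-triene | C[Si](C)(C)O[C@H]1C[C@H](C(C)=C)CC/C(C)=C/CC/C(C)=C/CC[C@]1(C)O[Si](C)(C)C | intermediate
14 | (1R,3S,4S,7E,11E)-cembra-7,11,15-triene-3,4-diol | O[C@H]1C[C@H](C(C)=C)CC/C(C)=C/CC/C(C)=C/CC[C@]1(C)O | intermediate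
15 | (1R,4S,7E,11E)-4-hydroxycembra-7,11,15-trien-3-one | O=C1C[C@H](C(C)=C)CC/C(C)=C/CC/C(C)=C/CC[C@]1(C)O | intermediate
16 | (1R,3R,4S,7E,11E)-cembra-7,11,15-triene-3,4-diol | O[C@@H]1C[C@H](C(C)=C)CC/C(C)=C/CC/C(C)=C/CC[C@]1(C)O | intermediate
17 | (1R,3R,4S,7E,11E,15RS)-cembra-7,11-diene-3,4,16-triol | O[C@@H]1C[C@H](C(C)CO)CC/C(C)=C/CC/C(C)=C/CC[C@]1(C)O | intermediate
18 | (1R,3R,4S,7E,11E,15S)-4-hydroxycembra-7,11-dien-16,3-olide | C[C@@H]1C(=O)O[C@@H]2C[C@H]1CC/C(C)=C/CC/C(C)=C/CC[C@]2(C)O | intermediate
19 | (1R,3R,4S,7S,8R,11E,15S)-8-bromo-4,7-epoxycembr-11-en-16,3-olide | C[C@@H]1C(=O)O[C@@H]2C[C@H]1CC/C(C)=C/CC[C@@](C)(Br)[C@@H]3CC[C@]2(C)O3 | intermediate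
20 | (1R,3R,4S,7S,8R,11S,12S,15S)-8-bromo-4,7:11,12-diepoxycembran-16,3-olide | C[C@@H]1C(=O)O[C@@H]2C[C@H]1CC[C@]3(C)O[C@H]3CC[C@@](C)(Br)[C@@H]4CC[C@]2(C)O4 | intermediate
21 | (1R,3R,4S,7E,11S,12S,15S)-11,12-epoxy-4-hydroxycembr-7-en-16,3-olide | C[C@@H]1C(=O)O[C@@H]2C[C@H]1CC[C@]3(C)O[C@H]3CC/C(C)=C/CC[C@]2(C)O | intermediate
22 | (1R,3R,4S,6E,8S,11S,12S,15S)-11,12-epoxy-8-hydroperoxy-4-hydroxycembr-6-en-16,3-olide (CNP0297487.4) | C[C@@H]1C(=O)O[C@@H]2C[C@H]1CC[C@]1(C)O[C@H]1CC[C@](C)(OO)/C=C/C[C@]2(C)O | target

Total step count: 13. Longest linear sequence: 13 steps (1 to 22).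

**Steps most likely to fail**

Step 6 is the proposed new reaction. It may give simple reduction of the aldehyde, intermolecular coupling, or a weak preference for the 4S diol. The fallback uses known chemistry and sets out from 12: stoichiometric low-valent titanium from TiCl3(DME)1.5 and Zn–Cu couple in DME at 25 °C, with 12 added by syringe pump over about 30 h. At room temperature this reagent stops at the 1,2-diol and is an established way to close fourteen-membered rings from keto aldehydes. Its surface-bound bis-ketyl should have the same syn-oxygen, anti-chain geometry, so the product is 14 (any 3-epimer is 16, and both are oxidized to 15). The route is rejoined at 14; no compound outside the list is made (F0).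

Step 11 depends on the peracid reaching the correct face of the 11,12-alkene, which is predicted only from the expected ring conformation. The fallback sets out from 18 and delivers the epoxide oxygen to the opposite face. NBS (2.2 equiv) in THF/H2O at 0 °C first forms the bromoether, then puts a bromonium ion on the accessible face of the 11,12-alkene; water opens it at the tertiary C12 from the other side. This gives the bromohydrin (1R,3R,4S,7S,8R,11R,12S,15S)-8,11-dibromo-4,7-epoxy-12-hydroxycembran-16,3-olide F1. K2CO3 in MeCN then closes the C12 oxygen onto C11 with inversion, and the route is rejoined at 20. Use this if the peracid gives mainly the 11,12-epimer.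

Step 13 can divide between abstraction at C6 (target) and at C19 (secondary hydroperoxide with an exocyclic alkene), and its face selectivity at C8 rests on ring conformation alone. The fallback sets out from 21 and replaces the light-driven oxygenation with a stoichiometric dark oxygen donor: triphenyl phosphite ozonide, made from P(OPh)3 and O3 in CH2Cl2 at −78 °C, then 21 and pyridine at −78 to −30 °C. This is a known ene-type allylic hydroperoxidation that needs no sensitizer or light, protects the hydroperoxide and epoxide from photochemical side reactions, and may shift the C6/C19 ratio through its bulkier oxygen donor. It arrives directly at 22; no compound outside the list is made (F0).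

Further compounds
F0 | step 6 | none | none
F1 | step 11 | (1R,3R,4S,7S,8R,11R,12S,15S)-8,11-dibromo-4,7-epoxy-12-hydroxycembran-16,3-olide | C[C@@H]1C(=O)O[C@@H]2C[C@H]1CC[C@](C)(O)[C@H](Br)CC[C@@](C)(Br)[C@@H]3CC[C@]2(C)O3
F0 | step 13 | none | none
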